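**Assumption:** the absolute configuration is taken exactly as written in the SMILES (decalin 1R,4R,4aS,6S,8aR; benzylic carbon S), and compounds 1, 3 and 7 are taken as commercially available.

**Atom labels used below:** C1 = ring CH bearing the side chain, C4 = ring carbinol carbon, C5 = ring-fusion CH, C7 = CH bearing the C3 unit, C10 = quaternary C–CH3, C11 = carbinol carbon of the C3 unit, C9′ = benzylic carbon. In names the decalin locants 1, 4, 4a, 6, 8a stand for C1, C4, C5, C7, C10.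

## Retrosynthetic overview

1. The usual disconnection (terpene enol ether plus benzylic cation at C1–C9′, decalin by Robinson annulation) is not used. The phenols and both CHO groups are unveiled last: 19 ⇐ 18 ⇐ dibromide 16 ⇐ 15.
2. C9′–H comes from ionic hydrogenation of a tertiary 2,4,6-trimethoxybenzylic cation, so the isobutyl C–C bond is the one disconnected. All three carbinol carbons (C4, C11, C9′) come from triketone 11 by Grignard additions.
3. Triketone 11 ⇐ cycloadduct 9 by thermodynamic epimerisation at C1, C5 and C7; only the quaternary C10 is set kinetically.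
4. Key step: Lewis-acid [4+2] of a carvone-derived 2-ethoxydiene with 2,4,6-trimethoxyphenyl vinyl ketone. It forms ring A, quaternary C10, the C4 carbonyl and the C1–C9′ acyl unit at once; the carvone stereocentre relays chirality to C10 and is then inverted.
5. Ring order: ring B (from (R)-carvone), then ring A (cycloaddition); the aromatic ring arrives on the dienophile.

## Route

**Step 1**
Reactants: 1 2′,4′,6′-trimethoxyacetophenone
Product: 2 1-(2,4,6-trimethoxyphenyl)prop-2-en-1-one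
Conditions: (CH2O)n, i-Pr2NH·CF3CO2H, CF3CO2H (10 mol%), THF, reflux
Reagents that add atoms: paraformaldehyde (formaldehyde), C=O
Why: Mannich-type α-methylenation of an aryl methyl ketone (aminomethylation then elimination); the vinyl ketone is used fresh.

**Step 2**
Reactants: 3 (R)-(−)-carvone
Product: 5 (5R)-2-methyl-5-(prop-1-en-2-yl)cyclohex-1-en-1-yl trifluoromethanesulfonate, via lithium enolate 4 (not isolated)
Conditions: LiBH(s-Bu)3, THF, −78 °C; then PhNTf2, −78 °C → rt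
Reagents that add atoms: N-phenylbis(trifluoromethanesulfonimide), O=S(=O)(N(c1ccccc1)S(=O)(=O)C(F)(F)F)C(F)(F)F; lithium tri-sec-butylborohydride (H; Li of 4), [Li+].CCC(C)[BH-](C(C)CC)C(C)CC
Why: Conjugate (1,4-) hydride reduction of the β-unsubstituted enone gives the tetrasubstituted enolate regiospecifically, and O-triflation traps it; the carvone stereocentre is untouched.

**Step 3**
Reactants: 5 (5R)-2-methyl-5-(prop-1-en-2-yl)cyclohex-1-en-1-yl trifluoromethanesulfonate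
Product: 6 (5R)-5-acetyl-2-methylcyclohex-1-en-1-yl trifluoromethanesulfonate
Conditions: OsO4 (2 mol%), NaIO4, 2,6-lutidine, dioxane/H2O, rt
Reagents that add atoms: sodium periodate (ketone oxygen, delivered through OsO4), [Na+].[O-]I(=O)(=O)=O
Why: Lemieux–Johnson cleavage of the electron-rich 1,1-disubstituted alkene; the electron-poor tetrasubstituted enol triflate is inert. The acetyl group makes this stereocentre epimerisable later.

**Step 4**
Reactants: 6 (5R)-5-acetyl-2-methylcyclohex-1-en-1-yl trifluoromethanesulfonate; 7 tributyl(1-ethoxyethenyl)stannane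
Product: 8 1-[(1R)-3-(1-ethoxyethenyl)-4-methylcyclohex-3-en-1-yl]ethan-1-one
Conditions: Pd(PPh3)4 (5 mol%), LiCl, CuI (10 mol%), THF, 65 °C
Reagents that add atoms: none
Why: Stille coupling of a vinyl triflate (oxidative addition to zerovalent palladium, transmetalation, reductive elimination) under neutral conditions that do not epimerise the α-acetyl centre.

**Step 5**
Reactants: 8 1-[(1R)-3-(1-ethoxyethenyl)-4-methylcyclohex-3-en-1-yl]ethan-1-one; 2 1-(2,4,6-trimethoxyphenyl)prop-2-en-1-one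
Product: 9 [(1R,6R,8aR)-6-acetyl-4-ethoxy-8a-methyl-1,2,3,5,6,7,8,8a-octahydronaphthalen-1-yl](2,4,6-trimethoxyphenyl)methanone
Conditions: Me2AlCl (0.3 equiv), CH2Cl2, −78 → −30 °C; Et3N quench
Reagents that add atoms: none
Why: Lewis-acid-promoted Diels–Alder reaction (asynchronous, possibly stepwise Mukaiyama–Michael then ring closure) with "para" regiochemistry set by the 2-ethoxy group. The dienophile should bond to C10 by axial attack on the ring B half-chair, cis to the pseudo-equatorial acetyl group (1,4-induction, as in alkylations of dihydrocarvone enolates), which sets the quaternary centre. The minor C10 epimer is removed by chromatography here, because after step 6 it would become the enantiomeric series. The endo/exo result at C1 is irrelevant (drawn endo).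

**Step 6**
Reactants: 9 [(1R,6R,8aR)-6-acetyl-4-ethoxy-8a-methyl-1,2,3,5,6,7,8,8a-octahydronaphthalen-1-yl](2,4,6-trimethoxyphenyl)methanone
Product: 11 [(1S,4aS,6S,8aS)-6-acetyl-8a-methyl-4-oxodecahydronaphthalen-1-yl](2,4,6-trimethoxyphenyl)methanone, via unequilibrated triketone 10 (not isolated)
Conditions: aq. HCl (cat.), THF, rt; then NaOMe, MeOH, 40 °C
Reagents that add atoms: water, O
Why: Enol ether hydrolysis, then base-mediated epimerisation under thermodynamic control: C5 goes to the trans ring fusion, the C7 acetyl to equatorial (this inverts the carvone-derived centre), and the C1 aroyl to equatorial. Conditions are kept mild so the 1,5-dicarbonyl does not undergo retro-Michael cleavage at C10.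

**Step 7**
Reactants: 11 [(1S,4aS,6S,8aS)-6-acetyl-8a-methyl-4-oxodecahydronaphthalen-1-yl](2,4,6-trimethoxyphenyl)methanone
Product: 12 [(1S,4R,4aS,6S,8aS)-4-hydroxy-6-(2-hydroxypropan-2-yl)-4,8a-dimethyldecahydronaphthalen-1-yl](2,4,6-trimethoxyphenyl)methanone
Conditions: MeMgBr (3.5 equiv), THF, −78 → 0 °C
Reagents that add atoms: methylmagnesium bromide, C[Mg]Br
Why: Grignard 1,2-addition to both unhindered ketones. At C4 the axial trajectory is blocked by the syn-axial C10 methyl, so methyl enters equatorially and gives the axial tertiary alcohol (4R). The di-ortho-substituted aryl ketone is too hindered to react.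

**Step 8**
Reactants: 12 [(1S,4R,4aS,6S,8aS)-4-hydroxy-6-(2-hydroxypropan-2-yl)-4,8a-dimethyldecahydronaphthalen-1-yl](2,4,6-trimethoxyphenyl)methanone
Product: 13 1-[(1S,4R,4aS,6S,8aS)-4-hydroxy-6-(2-hydroxypropan-2-yl)-4,8a-dimethyldecahydronaphthalen-1-yl]-3-methyl-1-(2,4,6-trimethoxyphenyl)but-3-en-1-ol
Conditions: CH2=C(CH3)CH2MgCl (6 equiv), THF, −40 → 0 °C; cold aq. NH4Cl
Reagents that add atoms: (2-methylallyl)magnesium chloride, CC(=C)C[Mg]Cl
Why: Allyl-type Grignard reagents add to very hindered ketones through a cyclic six-membered SE2′ transition state. The cold quench avoids retro-allylation; the new carbinol configuration is irrelevant because it is ionised in step 10.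

**Step 9**
Reactants: 13 1-[(1S,4R,4aS,6S,8aS)-4-hydroxy-6-(2-hydroxypropan-2-yl)-4,8a-dimethyldecahydronaphthalen-1-yl]-3-methyl-1-(2,4,6-trimethoxyphenyl)but-3-en-1-ol
Product: 14 1-[(1S,4R,4aS,6S,8aS)-4-hydroxy-6-(2-hydroxypropan-2-yl)-4,8a-dimethyldecahydronaphthalen-1-yl]-3-methyl-1-(2,4,6-trimethoxyphenyl)butan-1-ol
Conditions: H2 (1 atm), RhCl(PPh3)3 (5 mol%), benzene/EtOH, rt
Reagents that add atoms: none
Why: Homogeneous hydrogenation of the 1,1-disubstituted alkene gives the isobutyl group without hydrogenolysis of the benzylic C–O bond.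

**Step 10**
Reactants: 14 1-[(1S,4R,4aS,6S,8aS)-4-hydroxy-6-(2-hydroxypropan-2-yl)-4,8a-dimethyldecahydronaphthalen-1-yl]-3-methyl-1-(2,4,6-trimethoxyphenyl)butan-1-ol
Product: 15 2-[(1S)-1-[(1R,4R,4aS,6S,8aR)-4-hydroxy-6-(2-hydroxypropan-2-yl)-4,8a-dimethyldecahydronaphthalen-1-yl]-3-methylbutyl]-1,3,5-trimethoxybenzene
Conditions: Et3SiH (5 equiv), CF3CO2H (3 equiv), CH2Cl2, −40 °C
Reagents that add atoms: none
Why: Ionic hydrogenation (SN1). The trimethoxybenzylic tertiary alcohol ionises under conditions that should leave the two aliphatic tertiary carbinols intact. In the A1,3-minimised cation the C1–H bond eclipses the aryl side, so quaternary C10 shields one face and Et3SiH delivers hydride from the C2 side, which is predicted to give the 1′S centre.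

**Step 11**
Reactants: 15 2-[(1S)-1-[(1R,4R,4aS,6S,8aR)-4-hydroxy-6-(2-hydroxypropan-2-yl)-4,8a-dimethyldecahydronaphthalen-1-yl]-3-methylbutyl]-1,3,5-trimethoxybenzene
Product: 16 2,4-dibromo-6-[(1S)-1-[(1R,4R,4aS,6S,8aR)-4-hydroxy-6-(2-hydroxypropan-2-yl)-4,8a-dimethyldecahydronaphthalen-1-yl]-3-methylbutyl]-1,3,5-trimethoxybenzene
Conditions: NBS (2.1 equiv), MeCN, 0 °C
Reagents that add atoms: N-bromosuccinimide, O=C1CCC(=O)N1Br
Why: Electrophilic aromatic bromination of the two remaining positions of the highly activated ring; neutral conditions spare the tertiary alcohols.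

**Step 12**
Reactants: 16 2,4-dibromo-6-[(1S)-1-[(1R,4R,4aS,6S,8aR)-4-hydroxy-6-(2-hydroxypropan-2-yl)-4,8a-dimethyldecahydronaphthalen-1-yl]-3-methylbutyl]-1,3,5-trimethoxybenzene
Product: 18 5-[(1S)-1-[(1R,4R,4aS,6S,8aR)-4-hydroxy-6-(2-hydroxypropan-2-yl)-4,8a-dimethyldecahydronaphthalen-1-yl]-3-methylbutyl]-2,4,6-trimethoxybenzene-1,3-dicarbaldehyde, via tetralithiated intermediate 17 (not isolated)
Conditions: t-BuLi (7 equiv), THF, −78 °C; DMF, −78 °C → rt; aq. NH4Cl
Reagents that add atoms: N,N-dimethylformamide, CN(C)C=O; tert-butyllithium (Li of 17), [Li]C(C)(C)C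
Why: Double bromine–lithium exchange (each aryllithium is flanked by two chelating methoxy groups) followed by Bouveault formylation; the carbinols are carried as lithium alkoxides, so no acid touches them.

**Step 13**
Reactants: 18 5-[(1S)-1-[(1R,4R,4aS,6S,8aR)-4-hydroxy-6-(2-hydroxypropan-2-yl)-4,8a-dimethyldecahydronaphthalen-1-yl]-3-methylbutyl]-2,4,6-trimethoxybenzene-1,3-dicarbaldehyde
Product: 19 5-[(1S)-1-[(1R,4R,4aS,6S,8aR)-4-hydroxy-6-(2-hydroxypropan-2-yl)-4,8a-dimethyldecahydronaphthalen-1-yl]-3-methylbutyl]-2,4,6-trihydroxybenzene-1,3-dicarbaldehyde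
Conditions: NaSEt (12 equiv), DMF, 110 °C; then 1 M HCl
Reagents that add atoms: none
Why: Nucleophilic (SN2) O-demethylation by thiolate; every methoxy group is ortho or para to a formyl group and so is activated, and the basic conditions spare the acid-sensitive tertiary alcohols.

## Compound list

1 | 2′,4′,6′-trimethoxyacetophenone | CC(=O)c1c(OC)cc(OC)cc1OC | starting material
2 | 1-(2,4,6-trimethoxyphenyl)prop-2-en-1-one | C=CC(=O)c1c(OC)cc(OC)cc1OC | intermediate
3 | (R)-(−)-carvone, (5R)-2-methyl-5-(prop-1-en-2-yl)cyclohex-2-en-1-one | CC1=CC[C@H](CC1=O)C(C)=C | starting material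
4 | lithium (5R)-2-methyl-5-(prop-1-en-2-yl)cyclohex-1-en-1-olate (not isolated) | CC1=C(O[Li])C[C@@H](CC1)C(C)=C | intermediate
5 | (5R)-2-methyl-5-(prop-1-en-2-yl)cyclohex-1-en-1-yl trifluoromethanesulfonate | CC1=C(OS(=O)(=O)C(F)(F)F)C[C@@H](CC1)C(C)=C | intermediate
6 | (5R)-5-acetyl-2-methylcyclohex-1-en-1-yl trifluoromethanesulfonate | CC1=C(OS(=O)(=O)C(F)(F)F)C[C@@H](CC1)C(C)=O | intermediate
7 | tributyl(1-ethoxyethenyl)stannane | CCCC[Sn](CCCC)(CCCC)C(=C)OCC | starting material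
8 | 1-[(1R)-3-(1-ethoxyethenyl)-4-methylcyclohex-3-en-1-yl]ethan-1-one | CC1=C(C(=C)OCC)C[C@@H](CC1)C(C)=O | intermediate
9 | [(1R,6R,8aR)-6-acetyl-4-ethoxy-8a-methyl-1,2,3,5,6,7,8,8a-octahydronaphthalen-1-yl](2,4,6-trimethoxyphenyl)methanone (endo adduct; aroyl trans to the angular methyl, acetyl cis to C1) | COc1cc(OC)c(C(=O)[C@@H]2CCC(OCC)=C3C[C@H](C(C)=O)CC[C@]23C)c(OC)c1 | intermediate
10 | [(1R,6R,8aS)-6-acetyl-8a-methyl-4-oxodecahydronaphthalen-1-yl](2,4,6-trimethoxyphenyl)methanone, C4a epimers (not isolated) | COc1cc(OC)c(C(=O)[C@@H]2CCC(=O)C3C[C@H](C(C)=O)CC[C@]23C)c(OC)c1 | intermediate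
11 | [(1S,4aS,6S,8aS)-6-acetyl-8a-methyl-4-oxodecahydronaphthalen-1-yl](2,4,6-trimethoxyphenyl)methanone (trans-fused; aroyl and acetyl equatorial, methyl axial) | COc1cc(OC)c(C(=O)[C@H]2CCC(=O)[C@H]3C[C@@H](C(C)=O)CC[C@]23C)c(OC)c1 | intermediate
12 | [(1S,4R,4aS,6S,8aS)-4-hydroxy-6-(2-hydroxypropan-2-yl)-4,8a-dimethyldecahydronaphthalen-1-yl](2,4,6-trimethoxyphenyl)methanone | COc1cc(OC)c(C(=O)[C@H]2CC[C@@](C)(O)[C@H]3C[C@@H](C(C)(C)O)CC[C@]23C)c(OC)c1 | intermediate
13 | 1-[(1S,4R,4aS,6S,8aS)-4-hydroxy-6-(2-hydroxypropan-2-yl)-4,8a-dimethyldecahydronaphthalen-1-yl]-3-methyl-1-(2,4,6-trimethoxyphenyl)but-3-en-1-ol (benzylic carbinol: either epimer or both) | COc1cc(OC)c(C(O)(CC(C)=C)[C@H]2CC[C@@](C)(O)[C@H]3C[C@@H](C(C)(C)O)CC[C@]23C)c(OC)c1 | intermediate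
14 | 1-[(1S,4R,4aS,6S,8aS)-4-hydroxy-6-(2-hydroxypropan-2-yl)-4,8a-dimethyldecahydronaphthalen-1-yl]-3-methyl-1-(2,4,6-trimethoxyphenyl)butan-1-ol (benzylic carbinol: either epimer or both) | COc1cc(OC)c(C(O)(CC(C)C)[C@H]2CC[C@@](C)(O)[C@H]3C[C@@H](C(C)(C)O)CC[C@]23C)c(OC)c1 | intermediate
15 | 2-[(1S)-1-[(1R,4R,4aS,6S,8aR)-4-hydroxy-6-(2-hydroxypropan-2-yl)-4,8a-dimethyldecahydronaphthalen-1-yl]-3-methylbutyl]-1,3,5-trimethoxybenzene | CC(C)C[C@H](c1c(OC)cc(OC)cc1OC)[C@H]1CC[C@@](C)(O)[C@H]2C[C@@H](C(C)(C)O)CC[C@]12C | intermediate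
16 | 2,4-dibromo-6-[(1S)-1-[(1R,4R,4aS,6S,8aR)-4-hydroxy-6-(2-hydroxypropan-2-yl)-4,8a-dimethyldecahydronaphthalen-1-yl]-3-methylbutyl]-1,3,5-trimethoxybenzene | CC(C)C[C@H](c1c(OC)c(Br)c(OC)c(Br)c1OC)[C@H]1CC[C@@](C)(O)[C@H]2C[C@@H](C(C)(C)O)CC[C@]12C | intermediate
17 | 3,5-dilithio aryl species of 16 with both carbinols as lithium alkoxides (not isolated) | CC(C)C[C@H](c1c(OC)c([Li])c(OC)c([Li])c1OC)[C@H]1CC[C@@](C)(O[Li])[C@H]2C[C@@H](C(C)(C)O[Li])CC[C@]12C | intermediate
18 | 5-[(1S)-1-[(1R,4R,4aS,6S,8aR)-4-hydroxy-6-(2-hydroxypropan-2-yl)-4,8a-dimethyldecahydronaphthalen-1-yl]-3-methylbutyl]-2,4,6-trimethoxybenzene-1,3-dicarbaldehyde | CC(C)C[C@H](c1c(OC)c(C=O)c(OC)c(C=O)c1OC)[C@H]1CC[C@@](C)(O)[C@H]2C[C@@H](C(C)(C)O)CC[C@]12C | intermediate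
19 | 5-[(1S)-1-[(1R,4R,4aS,6S,8aR)-4-hydroxy-6-(2-hydroxypropan-2-yl)-4,8a-dimethyldecahydronaphthalen-1-yl]-3-methylbutyl]-2,4,6-trihydroxybenzene-1,3-dicarbaldehyde (CNP0409870.4) | CC(C)C[C@H](c1c(O)c(C=O)c(O)c(C=O)c1O)[C@H]1CC[C@@](C)(O)[C@H]2C[C@@H](C(C)(C)O)CC[C@]12C | target

## Summary and risk

Total step count: 13. Longest linear sequence: 12 steps (3 → 19, steps 2–13); step 1 makes the dienophile.

**Step 5 (cycloaddition).** The diene terminus that becomes C10 is fully substituted, and facial control is only 1,4-induction from the acetyl-bearing centre, so both reactivity and the C10 ratio are uncertain.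
Fallback: set out from 5 and keep the isopropenyl group so that only one ketone is enolisable. Stille coupling of 5 with 7 (Pd(PPh3)4, LiCl) gives (4R)-2-(1-ethoxyethenyl)-1-methyl-4-(prop-1-en-2-yl)cyclohex-1-ene F1, which acidic work-up hydrolyses to 1-[(5R)-2-methyl-5-(prop-1-en-2-yl)cyclohex-1-en-1-yl]ethan-1-one F2. Kinetic deprotonation of the acetyl methyl (LiN(i-Pr)2, THF, −78 °C) and addition of 2 starts an anionic Michael–Michael ring closure: the dienolate adds to the vinyl ketone, and the resulting aryl ketone enolate closes onto the β,β-disubstituted enone, axially and cis to the isopropenyl group. This gives [(6R,8aS)-8a-methyl-4-oxo-6-(prop-1-en-2-yl)decahydronaphthalen-1-yl](2,4,6-trimethoxyphenyl)methanone F3 as C1/C4a epimers. OsO4/NaIO4 cleavage gives [(6R,8aS)-6-acetyl-8a-methyl-4-oxodecahydronaphthalen-1-yl](2,4,6-trimethoxyphenyl)methanone F4 as C1/C4a epimers, and NaOMe/MeOH equilibration brings the material back to the route at 11.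

**Step 8 (addition to the very hindered aryl ketone).** Enolisation, retro-allylation or no reaction are all possible.
Fallback: set out from 12 and replace carbonyl addition by olefination, hydroboration and cross-coupling. The small, non-reducing reagent Me3SiCH2Li/CeCl3 adds to give 1-[(1S,4R,4aS,6S,8aS)-4-hydroxy-6-(2-hydroxypropan-2-yl)-4,8a-dimethyldecahydronaphthalen-1-yl]-1-(2,4,6-trimethoxyphenyl)-2-(trimethylsilyl)ethan-1-ol F5. Peterson elimination (KH, THF) gives 2-{1-[(1S,4R,4aS,6S,8aR)-4-hydroxy-6-(2-hydroxypropan-2-yl)-4,8a-dimethyldecahydronaphthalen-1-yl]ethenyl}-1,3,5-trimethoxybenzene F6. Excess 9-BBN places boron on the CH2 terminus and hydrogen on C9′, expected from the face remote from C10 as in step 10, to give 9-{(2S)-2-[(1R,4R,4aS,6S,8aR)-4-hydroxy-6-(2-hydroxypropan-2-yl)-4,8a-dimethyldecahydronaphthalen-1-yl]-2-(2,4,6-trimethoxyphenyl)ethyl}-9-borabicyclo[3.3.1]nonane F7. B-alkyl Suzuki–Miyaura coupling with 2-bromopropene (PdCl2(dppf), K3PO4, THF/H2O) gives 2-[(1S)-1-[(1R,4R,4aS,6S,8aR)-4-hydroxy-6-(2-hydroxypropan-2-yl)-4,8a-dimethyldecahydronaphthalen-1-yl]-3-methylbut-3-en-1-yl]-1,3,5-trimethoxybenzene F8. Hydrogenation over RhCl(PPh3)3 comes back to the route at 15, bypassing steps 9 and 10.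

**Step 10 (C9′ configuration).** The selectivity rests on a conformational model of a crowded cation and could be low.
Fallback: set out from 14 and switch from substrate control to catalyst control. Mild dehydration (pyridinium p-toluenesulfonate, benzene, 40 °C; only the benzylic carbinol ionises) gives 2-[(1Z)-1-[(1S,4R,4aS,6S,8aR)-4-hydroxy-6-(2-hydroxypropan-2-yl)-4,8a-dimethyldecahydronaphthalen-1-yl]-3-methylbut-1-en-1-yl]-1,3,5-trimethoxybenzene F9. Asymmetric hydrogenation (H2 50–100 bar, [Ir(cod)(L)][B(3,5-(CF3)2C6H3)4], L = 4-tert-butyl-2-[2-(diphenylphosphanyl)phenyl]-4,5-dihydro-1,3-oxazole, whichever enantiomer gives the 1′S centre) comes back to the route at 15.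

## Further compounds

F1 | step 5 | (4R)-2-(1-ethoxyethenyl)-1-methyl-4-(prop-1-en-2-yl)cyclohex-1-ene | CC1=C(C(=C)OCC)C[C@@H](CC1)C(C)=C
F2 | step 5 | 1-[(5R)-2-methyl-5-(prop-1-en-2-yl)cyclohex-1-en-1-yl]ethan-1-one | CC1=C(C(C)=O)C[C@@H](CC1)C(C)=C
F3 | step 5 | [(6R,8aS)-8a-methyl-4-oxo-6-(prop-1-en-2-yl)decahydronaphthalen-1-yl](2,4,6-trimethoxyphenyl)methanone (C1/C4a epimers) | COc1cc(OC)c(C(=O)C2CCC(=O)C3C[C@H](C(C)=C)CC[C@]23C)c(OC)c1
F4 | step 5 | [(6R,8aS)-6-acetyl-8a-methyl-4-oxodecahydronaphthalen-1-yl](2,4,6-trimethoxyphenyl)methanone (C1/C4a epimers) | COc1cc(OC)c(C(=O)C2CCC(=O)C3C[C@H](C(C)=O)CC[C@]23C)c(OC)c1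
F5 | step 8 | 1-[(1S,4R,4aS,6S,8aS)-4-hydroxy-6-(2-hydroxypropan-2-yl)-4,8a-dimethyldecahydronaphthalen-1-yl]-1-(2,4,6-trimethoxyphenyl)-2-(trimethylsilyl)ethan-1-ol | COc1cc(OC)c(C(O)(C[Si](C)(C)C)[C@H]2CC[C@@](C)(O)[C@H]3C[C@@H](C(C)(C)O)CC[C@]23C)c(OC)c1
F6 | step 8 | 2-{1-[(1S,4R,4aS,6S,8aR)-4-hydroxy-6-(2-hydroxypropan-2-yl)-4,8a-dimethyldecahydronaphthalen-1-yl]ethenyl}-1,3,5-trimethoxybenzene | C=C(c1c(OC)cc(OC)cc1OC)[C@H]1CC[C@@](C)(O)[C@H]2C[C@@H](C(C)(C)O)CC[C@]12C
F7 | step 8 | 9-{(2S)-2-[(1R,4R,4aS,6S,8aR)-4-hydroxy-6-(2-hydroxypropan-2-yl)-4,8a-dimethyldecahydronaphthalen-1-yl]-2-(2,4,6-trimethoxyphenyl)ethyl}-9-borabicyclo[3.3.1]nonane | COc1cc(OC)c([C@@H](CB2C3CCCC2CCC3)[C@H]2CC[C@@](C)(O)[C@H]3C[C@@H](C(C)(C)O)CC[C@]23C)c(OC)c1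
F8 | step 8 | 2-[(1S)-1-[(1R,4R,4aS,6S,8aR)-4-hydroxy-6-(2-hydroxypropan-2-yl)-4,8a-dimethyldecahydronaphthalen-1-yl]-3-methylbut-3-en-1-yl]-1,3,5-trimethoxybenzene | CC(=C)C[C@H](c1c(OC)cc(OC)cc1OC)[C@H]1CC[C@@](C)(O)[C@H]2C[C@@H](C(C)(C)O)CC[C@]12C
F9 | step 10 | 2-[(1Z)-1-[(1S,4R,4aS,6S,8aR)-4-hydroxy-6-(2-hydroxypropan-2-yl)-4,8a-dimethyldecahydronaphthalen-1-yl]-3-methylbut-1-en-1-yl]-1,3,5-trimethoxybenzene | CC(C)/C=C(\c1c(OC)cc(OC)cc1OC)[C@H]1CC[C@@](C)(O)[C@H]2C[C@@H](C(C)(C)O)CC[C@]12C
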